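**Plan**

- Retrosynthetic cuts, in order: the two aryl–CHO bonds (formylation); the C-α–CH2 bond of the isobutyl group (benzylic cation plus methallylsilane); the two bonds from C6 and C7 to the CMe2 carbon (carbene addition); the aryl–C-α bond (Parham closure onto an ester); last the C3a–C7a and C4–C5 bonds of the hydrindane (intramolecular Diels–Alder). The open trienone comes from an aryl ether SN2, a malonate alkylation and an aldol condensation.
- Enabling feature: the cyclopentane and cyclohexane rings are a cis-fused hydrindane. Its ring-fusion carbon C3a carries the aryl ether oxygen, the adjacent C4 carries its methyl cis to that oxygen, and C7a carries its hydrogen on the same face. This is the pattern a (Z)-2-aryloxybut-2-enoyl dienophile leaves after suprafacial addition to a butadiene, so the tertiary aryl ether can be made earlier at a primary carbon.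
- Forward order of rings: acyclic aryloxy trienone, then cyclohexene and cyclopentanone together (step 6), then the seven-membered benzo-fused oxacycle (step 10), then the cyclopropane (steps 15–16), then side chain and aldehydes.
- Stereochemistry: a chiral boron Lewis acid fixes C3a, C4 and C7a in the cycloaddition. C1 is fixed because only the ester cis to the ether can reach the aryllithium. The cyclopropane comes from convex-face carbene addition, and C-α from exo attack of the allylsilane on the benzylic cation.
- Locants (indene numbering of the hydrindane): C1 = malonate-derived quaternary carbon, C3 = tether carbonyl carbon, C3a = O-bearing fusion carbon, C4 = CH–CH3, C6/C7 = alkene (later cyclopropane) carbons, C7a = fusion CH; C-α = benzylic carbon.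

Key step: step 6

Remarks (assumptions on the chemistry):
- 3,5-Bis(benzyloxy)phenol is taken as a purchasable phloroglucinol derivative.
- The (S)-prolinol-derived catalyst is written for step 6; its sense of induction on this enone is not secured by the usual binding model, and the equally available antipode is used if the mirror-image adduct forms.
- The carbinol or ether centres at C3 (hydroxy compound and thionocarbonate) and at C-α (diol through the gem-dimethylcyclopropane methyl ether) are left undefined, because each is later removed or ionised.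

**Route**

Step 1
Reactants: 1 3,5-bis(benzyloxy)phenol
Product: 2 3,5-bis(benzyloxy)-2-bromophenol
Conditions: NBS (1.0 equiv), i-Pr2NH (10 mol%), CH2Cl2, −78 → 0 °C
Reagents that add atoms: N-bromosuccinimide, O=C1CCC(=O)N1Br
Why: Amine-catalysed NBS bromination (electrophilic aromatic substitution) of a phenol is ortho-selective, and the two ortho positions of 1 are equivalent, so one monobromide should result.

Step 2
Reactants: 2 3,5-bis(benzyloxy)-2-bromophenol; 3 1,3-dichloropropan-2-one
Product: 4 1-[3,5-bis(benzyloxy)-2-bromophenoxy]-3-chloropropan-2-one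
Conditions: 3 (4 equiv), K2CO3, acetone, rt
Reagents that add atoms: none
Why: Williamson ether synthesis by SN2 of the phenoxide at a primary carbon activated by the adjacent carbonyl; the excess of 3 should suppress the diaryl ether.

Step 3
Reactants: 5 (E)-but-2-enal; 6 dimethyl malonate
Product: 7 dimethyl 2-[(2E)-but-2-en-1-ylidene]propanedioate
Conditions: TiCl4, pyridine, THF, 0 °C → rt
Reagents that add atoms: none
Why: Knoevenagel condensation under TiCl4/pyridine is the standard way to condense malonates with enals without conjugate addition, and the (E)-alkene of the aldehyde is kept.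

Step 4
Reactants: 7 dimethyl 2-[(2E)-but-2-en-1-ylidene]propanedioate; 4 1-[3,5-bis(benzyloxy)-2-bromophenoxy]-3-chloropropan-2-one
Product: 9 dimethyl 2-{3-[3,5-bis(benzyloxy)-2-bromophenoxy]-2-oxopropyl}-2-[(1E)-buta-1,3-dien-1-yl]propanedioate, via sodium dienolate 8 (not isolated)
Conditions: NaH, THF, 0 °C; then 4, Bu4NI (cat.), 0 °C → rt
Reagents that add atoms: none
Why: Deconjugative alkylation of the extended malonate enolate occurs at its α-carbon by SN2 on the very reactive α-chloro ketone, giving the quaternary malonate and leaving the (E)-configured terminal 1,3-diene.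

Step 5
Reactants: 9 dimethyl 2-{3-[3,5-bis(benzyloxy)-2-bromophenoxy]-2-oxopropyl}-2-[(1E)-buta-1,3-dien-1-yl]propanedioate
Product: 13 dimethyl 2-{(3Z)-3-[3,5-bis(benzyloxy)-2-bromophenoxy]-2-oxopent-3-en-1-yl}-2-[(1E)-buta-1,3-dien-1-yl]propanedioate, via lithium enolate 10 (not isolated), via lithium aldolate 11 (not isolated), via β-mesyloxy ketone 12 (not isolated)
Conditions: LiN(SiMe3)2, THF, −78 °C; MeCHO; MsCl, −78 → 0 °C; DBU, 0 °C → rt
Reagents that add atoms: acetaldehyde, CC=O
Why: Directed aldol addition followed by E1cB elimination of the mesylate (aldol condensation): kinetic deprotonation should occur at the more acidic aryloxy-methylene (the other α-CH2 is neopentyl), and elimination should favour the (Z)-enone with CH3 anti to the acyl group, the minor (E)-isomer being removed by chromatography.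

Step 6
Reactants: 13 dimethyl 2-{(3Z)-3-[3,5-bis(benzyloxy)-2-bromophenoxy]-2-oxopent-3-en-1-yl}-2-[(1E)-buta-1,3-dien-1-yl]propanedioate
Product: 14 dimethyl (3aS,4S,7aR)-3a-[3,5-bis(benzyloxy)-2-bromophenoxy]-4-methyl-3-oxo-2,3,3a,4,5,7a-hexahydro-1H-indene-1,1-dicarboxylate
Conditions: oxazaborolidinium salt from (S)-3,3-diphenyl-1-(2-methylphenyl)tetrahydro-1H,3H-pyrrolo[1,2-c][1,3,2]oxazaborole and HN(SO2CF3)2 (20 mol%), CH2Cl2, −40 → −20 °C
Reagents that add atoms: none
Why: Proposed new method: the cationic boron Lewis acid binds the ketone oxygen and lowers the LUMO of the 2-aryloxy enone, which then adds the tethered (E)-butadienyl group in a concerted suprafacial [4+2] process; the closest known reaction type is the chiral Lewis acid-catalysed intramolecular Diels–Alder reaction of 1,6,8-nonatrien-3-ones, extended here to an α-aryloxy, β-methyl (trisubstituted) dienophile. The cyclohexene closes by bond formation at both diene termini (C3a–C7a and C4–C5), and the cyclopentanone closes through the same C3a–C7a bond across the three-atom tether in the fused mode, with the tether carbonyl inside the new ring. C3a and C4 take their relative configuration from the (Z)-alkene (aryloxy and CH3 stay cis), C7a from the tether-carbonyl-endo transition state that gives the cis ring fusion with H-7a cis to the aryloxy group, and all three take their absolute sense from the enone face left open by the aryl groups of the catalyst. The step needs endo selectivity, which the short ketone-containing tether favours; π-facial selectivity, which only the catalyst can supply because the malonate tether is achiral; and enough dienophile reactivity, which the gem-diester and the strong cationic Lewis acid are meant to provide against the donor aryloxy group.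

Step 7
Reactants: 14 dimethyl (3aS,4S,7aR)-3a-[3,5-bis(benzyloxy)-2-bromophenoxy]-4-methyl-3-oxo-2,3,3a,4,5,7a-hexahydro-1H-indene-1,1-dicarboxylate
Product: 15 dimethyl (3aS,4S,7aR)-3a-[3,5-bis(benzyloxy)-2-bromophenoxy]-3-hydroxy-4-methyl-2,3,3a,4,5,7a-hexahydro-1H-indene-1,1-dicarboxylate (C3 epimers)
Conditions: NaBH4, MeOH/THF, 0 °C
Reagents that add atoms: none
Why: Borohydride reduction is selective for the ketone over the hindered esters, the alkene and the aryl bromide; the new carbinol centre is removed in step 9.

Step 8
Reactants: 15 dimethyl (3aS,4S,7aR)-3a-[3,5-bis(benzyloxy)-2-bromophenoxy]-3-hydroxy-4-methyl-2,3,3a,4,5,7a-hexahydro-1H-indene-1,1-dicarboxylate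
Product: 16 dimethyl (3aS,4S,7aR)-3a-[3,5-bis(benzyloxy)-2-bromophenoxy]-4-methyl-3-[(phenoxycarbonothioyl)oxy]-2,3,3a,4,5,7a-hexahydro-1H-indene-1,1-dicarboxylate
Conditions: PhOC(S)Cl, pyridine, DMAP (cat.), CH2Cl2, rt
Reagents that add atoms: O-phenyl chlorothionoformate, S=C(Cl)Oc1ccccc1
Why: DMAP-catalysed acylation of the secondary alcohol gives the thionocarbonate needed for Barton–McCombie deoxygenation under non-basic conditions that should not lactonise the hydroxy diester.

Step 9
Reactants: 16 dimethyl (3aS,4S,7aR)-3a-[3,5-bis(benzyloxy)-2-bromophenoxy]-4-methyl-3-[(phenoxycarbonothioyl)oxy]-2,3,3a,4,5,7a-hexahydro-1H-indene-1,1-dicarboxylate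
Product: 17 dimethyl (3aS,4S,7aR)-3a-[3,5-bis(benzyloxy)-2-bromophenoxy]-4-methyl-2,3,3a,4,5,7a-hexahydro-1H-indene-1,1-dicarboxylate
Conditions: (Me3Si)3SiH, AIBN (cat.), toluene, 80 °C
Reagents that add atoms: none
Why: Barton–McCombie deoxygenation; the silyl radical adds to C=S much faster than it abstracts bromine from the electron-rich aryl bromide, and the secondary C3 radical is then reduced by Si–H.

Step 10
Reactants: 17 dimethyl (3aS,4S,7aR)-3a-[3,5-bis(benzyloxy)-2-bromophenoxy]-4-methyl-2,3,3a,4,5,7a-hexahydro-1H-indene-1,1-dicarboxylate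
Product: 19 cage keto ester (C-α ketone carbon joins arene C2 to C1; C1 keeps one CO2Me), via aryllithium 18 (not isolated)
Conditions: n-BuLi (1.05 equiv), THF, −100 → −78 °C; then H2O
Reagents that add atoms: none
Why: Parham cyclisation: bromine–lithium exchange at the doubly alkoxy-flanked position outruns butyllithium addition to the hindered esters, and the aryllithium can reach only the ester cis to the ether oxygen, so the seven-membered ring closes and C1 becomes a defined quaternary centre.

Step 11
Reactants: 19 cage keto ester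
Product: 20 cage diol (C-α–OH and C1–CH2OH)
Conditions: LiAlH4, THF, 0 °C; aq. NaOH work-up
Reagents that add atoms: none
Why: Hydride reduction converts the aryl ketone to the benzylic carbinol and the ester to the primary alcohol in one operation; the carbinol configuration is immaterial.

Step 12
Reactants: 20 cage diol
Product: 21 cage C-α methyl ether with C1–CH2OH
Conditions: MeOH, PPTS (cat.), rt
Reagents that add atoms: methanol, CO
Why: SN1 solvolysis through the 2,4,6-trialkoxybenzylic cation etherifies only the benzylic alcohol, masking it as a group that ionises again in step 17.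

Step 13
Reactants: 21 cage C-α methyl ether with C1–CH2OH
Product: 22 cage C1–CH2 methanesulfonate
Conditions: MsCl, Et3N, CH2Cl2, 0 °C
Reagents that add atoms: methanesulfonyl chloride, CS(=O)(=O)Cl
Why: Sulfonylation of the primary alcohol under buffered conditions that should leave the acid-labile benzylic ether intact.

Step 14
Reactants: 22 cage C1–CH2 methanesulfonate
Product: 23 cage C1-methyl alkene (C-α–OMe, C6=C7)
Conditions: LiBHEt3, THF, 0 → 50 °C
Reagents that add atoms: none
Why: SN2 displacement of a neopentyl sulfonate by hydride is the classical use of LiBHEt3, and no free hydroxyl is present to divert the mesylate.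

Step 15
Reactants: 23 cage C1-methyl alkene
Product: 24 cage 6,7-dibromocyclopropane
Conditions: CHBr3, KOt-Bu, pentane, 0 °C → rt
Reagents that add atoms: bromoform, BrC(Br)Br
Why: Stereospecific cis [2+1] addition of dibromocarbene to the only alkene should occur on the convex cyclohexene face that carries H-7a, the ether oxygen and the C4 methyl, because the other face lies over the C2–C3 bridge; this sets C6 and C7.

Step 16
Reactants: 24 cage 6,7-dibromocyclopropane
Product: 26 cage gem-dimethylcyclopropane (C-α–OMe), via lithium cyclopropyl(methyl)cuprate 25 (not isolated)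
Conditions: Me2CuLi (from CuI and MeLi; excess), Et2O, −40 → 0 °C; then MeI, 0 °C → rt
Reagents that add atoms: lithium dimethylcuprate, [Li+].C[Cu-]C; iodomethane, CI
Why: gem-Dimethylation of a dibromocyclopropane by bromine–copper exchange, 1,2-methyl shift and alkylation of the cyclopropylcuprate with MeI is established on bicyclo[4.1.0]heptanes, and no cuprate-sensitive group remains.

Step 17
Reactants: 26 cage gem-dimethylcyclopropane (C-α–OMe)
Product: 27 cage C-α-(2-methylallyl) compound
Conditions: CH2=C(CH3)CH2SiMe3, Me3SiOTf (20 mol%), CH2Cl2, −78 °C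
Reagents that add atoms: trimethyl(2-methylallyl)silane, C=C(C)C[Si](C)(C)C
Why: Hosomi–Sakurai-type SN1 allylation: the silyl triflate ionises the methyl ether to the trialkoxybenzylic cation, and the allylsilane should attack the exo face turned toward the one-carbon bridge C7a, not the face under the C2–C3 bridge, which sets C-α.

Step 18
Reactants: 27 cage C-α-(2-methylallyl) compound
Product: 28 cage isobutyl diphenol
Conditions: H2 (1 atm), Pd on carbon (10% Pd), EtOAc/EtOH, rt
Reagents that add atoms: none
Why: Heterogeneous hydrogenation saturates the 1,1-disubstituted alkene and hydrogenolyses both benzyl ethers, while the alkyl cyclopropane and the tertiary aryl ether should be inert at ambient pressure.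

Step 19
Reactants: 28 cage isobutyl diphenol
Product: 30 CNP0202714.1, via bis(α-chloro ether) 29 (not isolated)
Conditions: Cl2CHOMe, TiCl4, CH2Cl2, −78 → 0 °C; then H2O
Reagents that add atoms: dichloromethyl methyl ether, COC(Cl)Cl; water, O
Why: Rieche formylation directed by the titanium phenoxides substitutes the only two free ring positions, each ortho to a hydroxyl, and hydrolysis of the α-chloro ethers releases the two aldehydes.

**Compound list**

1 | 3,5-bis(benzyloxy)phenol | Oc1cc(OCc2ccccc2)cc(OCc2ccccc2)c1 | starting material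
2 | 3,5-bis(benzyloxy)-2-bromophenol | Oc1cc(OCc2ccccc2)cc(OCc2ccccc2)c1Br | intermediate
3 | 1,3-dichloropropan-2-one (1,3-dichloroacetone) | ClCC(=O)CCl | starting material
4 | 1-[3,5-bis(benzyloxy)-2-bromophenoxy]-3-chloropropan-2-one | O=C(CCl)COc1cc(OCc2ccccc2)cc(OCc2ccccc2)c1Br | intermediate
5 | (E)-but-2-enal (crotonaldehyde) | C/C=C/C=O | starting material
6 | dimethyl malonate | COC(=O)CC(=O)OC | starting material
7 | dimethyl 2-[(2E)-but-2-en-1-ylidene]propanedioate | C/C=C/C=C(C(=O)OC)C(=O)OC | intermediate
8 | sodium dienolate of 7 (carbanion at the malonate carbon, (E)-dienyl) | [Na+].COC(=O)[C-](/C=C/C=C)C(=O)OC | intermediate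
9 | dimethyl 2-{3-[3,5-bis(benzyloxy)-2-bromophenoxy]-2-oxopropyl}-2-[(1E)-buta-1,3-dien-1-yl]propanedioate | O=C(COc1cc(OCc2ccccc2)cc(OCc2ccccc2)c1Br)CC(C(=O)OC)(C(=O)OC)/C=C/C=C | intermediate
10 | lithium enolate of 9 at the aryloxy-bearing carbon (enolate geometry not specified) | [Li+].[O-]C(=COc1cc(OCc2ccccc2)cc(OCc2ccccc2)c1Br)CC(C(=O)OC)(C(=O)OC)/C=C/C=C | intermediate
11 | lithium aldolate from 10 and acetaldehyde (diastereomers) | [Li+].CC([O-])C(Oc1cc(OCc2ccccc2)cc(OCc2ccccc2)c1Br)C(=O)CC(C(=O)OC)(C(=O)OC)/C=C/C=C | intermediate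
12 | β-mesyloxy ketone from 11 (diastereomers) | CC(OS(C)(=O)=O)C(Oc1cc(OCc2ccccc2)cc(OCc2ccccc2)c1Br)C(=O)CC(C(=O)OC)(C(=O)OC)/C=C/C=C | intermediate
13 | dimethyl 2-{(3Z)-3-[3,5-bis(benzyloxy)-2-bromophenoxy]-2-oxopent-3-en-1-yl}-2-[(1E)-buta-1,3-dien-1-yl]propanedioate | C/C=C(\Oc1cc(OCc2ccccc2)cc(OCc2ccccc2)c1Br)C(=O)CC(C(=O)OC)(C(=O)OC)/C=C/C=C | intermediate
14 | dimethyl (3aS,4S,7aR)-3a-[3,5-bis(benzyloxy)-2-bromophenoxy]-4-methyl-3-oxo-2,3,3a,4,5,7a-hexahydro-1H-indene-1,1-dicarboxylate (cis-fused; aryloxy, 4-CH3 and H-7a on one face) | O(c1cc(OCc2ccccc2)cc(OCc2ccccc2)c1Br)[C@]12C(=O)CC(C(=O)OC)(C(=O)OC)[C@H]1C=CC[C@@H]2C | intermediate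
15 | 3-hydroxy analogue of 14, (3aS,4S,7aR), C3 epimers | O(c1cc(OCc2ccccc2)cc(OCc2ccccc2)c1Br)[C@]12C(O)CC(C(=O)OC)(C(=O)OC)[C@H]1C=CC[C@@H]2C | intermediate
16 | 3-O-(phenoxycarbonothioyl) derivative of 15, (3aS,4S,7aR), C3 epimers | O(c1cc(OCc2ccccc2)cc(OCc2ccccc2)c1Br)[C@]12C(OC(=S)Oc3ccccc3)CC(C(=O)OC)(C(=O)OC)[C@H]1C=CC[C@@H]2C | intermediate
17 | dimethyl (3aS,4S,7aR)-3a-[3,5-bis(benzyloxy)-2-bromophenoxy]-4-methyl-2,3,3a,4,5,7a-hexahydro-1H-indene-1,1-dicarboxylate | O(c1cc(OCc2ccccc2)cc(OCc2ccccc2)c1Br)[C@]12CCC(C(=O)OC)(C(=O)OC)[C@H]1C=CC[C@@H]2C | intermediate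
18 | aryllithium from 17 (Li in place of Br) | O(c1cc(OCc2ccccc2)cc(OCc2ccccc2)c1[Li])[C@]12CCC(C(=O)OC)(C(=O)OC)[C@H]1C=CC[C@@H]2C | intermediate
19 | cage keto ester: the C1 ester cis to the ether oxygen has become the aryl ketone carbon C-α bonded to arene C2 (seven-membered ring O–C3a–C7a–C1–C-α–aryl C2–aryl C1); C1 keeps CO2Me on the face of C7; C3a, C4, C7a as in 17 | O=C1c2c(OCc3ccccc3)cc(OCc3ccccc3)cc2O[C@]23CC[C@@]1(C(=O)OC)[C@H]2C=CC[C@@H]3C | intermediate
20 | cage diol: C-α–OH (epimers) and C1–CH2OH | OC1c2c(OCc3ccccc3)cc(OCc3ccccc3)cc2O[C@]23CC[C@@]1(CO)[C@H]2C=CC[C@@H]3C | intermediate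
21 | cage C-α methyl ether (epimers) with C1–CH2OH | COC1c2c(OCc3ccccc3)cc(OCc3ccccc3)cc2O[C@]23CC[C@@]1(CO)[C@H]2C=CC[C@@H]3C | intermediate
22 | methanesulfonate of 21 | COC1c2c(OCc3ccccc3)cc(OCc3ccccc3)cc2O[C@]23CC[C@@]1(COS(C)(=O)=O)[C@H]2C=CC[C@@H]3C | intermediate
23 | cage C1-methyl compound with C-α–OMe and C6=C7 alkene | COC1c2c(OCc3ccccc3)cc(OCc3ccccc3)cc2O[C@]23CC[C@@]1(C)[C@H]2C=CC[C@@H]3C | intermediate
24 | 6,7-dibromocyclopropane of 23, CBr2 on the cyclohexane face carrying H-7a, the ether O and 4-CH3 | COC1c2c(OCc3ccccc3)cc(OCc3ccccc3)cc2O[C@]23CC[C@@]1(C)[C@H]2[C@H]1[C@@H](C[C@@H]3C)C1(Br)Br | intermediate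
25 | lithium methyl(1-methylcyclopropyl)cuprate derived from 24 | [Li+].COC1c2c(OCc3ccccc3)cc(OCc3ccccc3)cc2O[C@]23CC[C@@]1(C)[C@H]2[C@H]1[C@@H](C[C@@H]3C)C1(C)[Cu-]C | intermediate
26 | gem-dimethylcyclopropane with C-α–OMe (epimers at C-α) | COC1c2c(OCc3ccccc3)cc(OCc3ccccc3)cc2O[C@]23CC[C@@]1(C)[C@H]2[C@H]1[C@@H](C[C@@H]3C)C1(C)C | intermediate
27 | C-α-(2-methylallyl) compound, side chain exo (on the side of C7a), bis(benzyl ether) | C=C(C)C[C@H]1c2c(OCc3ccccc3)cc(OCc3ccccc3)cc2O[C@]23CC[C@@]1(C)[C@H]2[C@H]1[C@@H](C[C@@H]3C)C1(C)C | intermediate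
28 | C-α-isobutyl diphenol (target lacking both formyl groups) | CC(C)C[C@H]1c2c(O)cc(O)cc2O[C@]23CC[C@@]1(C)[C@H]2[C@H]1[C@@H](C[C@@H]3C)C1(C)C | intermediate
29 | bis[chloro(methoxy)methyl] derivative of 28 at the two free ring positions | CC(C)C[C@H]1c2c(O)c(C(Cl)OC)c(O)c(C(Cl)OC)c2O[C@]23CC[C@@]1(C)[C@H]2[C@H]1[C@@H](C[C@@H]3C)C1(C)C | intermediate
30 | CNP0202714.1 | CC(C)C[C@H]1c2c(O)c(C=O)c(O)c(C=O)c2O[C@]23CC[C@@]1(C)[C@H]2[C@H]1[C@@H](C[C@@H]3C)C1(C)C | target

**Step count and risks**

Total: 19 steps. Longest linear sequence: 18 steps (from 1 through steps 1, 2 and 4–19; step 3 is the only side branch).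

Steps most likely to fail:

Step 6. The catalyst may discriminate the two enone faces poorly, because the dienophile has no α-hydrogen for the usual second contact and the aryl ether oxygen can compete for boron. An uncatalysed background cycloaddition would also erode the enantiomeric purity. Fallback: from 13 the cycloaddition is promoted by the achiral Lewis acid Me2AlCl (CH2Cl2, −78 → 0 °C), an established way to close ketone-activated trienes. This should give the racemic cis-fused adduct, that is 14 together with its mirror image dimethyl (3aR,4R,7aS)-3a-[3,5-bis(benzyloxy)-2-bromophenoxy]-4-methyl-3-oxo-2,3,3a,4,5,7a-hexahydro-1H-indene-1,1-dicarboxylate F1. The enantiomers are separated by preparative chromatography on a chiral stationary phase, and the (3aS,4S,7aR) enantiomer re-enters the route as 14 before step 7.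

Step 17. Facial selectivity in the capture of the benzylic cation may be poor or reversed, since the two faces differ only by the one-carbon bridge with its hydrogen against the two-carbon bridge. Fallback: from 26, oxidation with DDQ in wet CH2Cl2 removes the benzylic hydrogen of the electron-rich methyl ether and should give the cage aryl ketone F2. 2-Methylallylmagnesium chloride (THF, 0 °C) adds to it to give the tertiary carbinol F3. BF3·OEt2 with Et3SiH at −78 °C then ionises it and delivers hydride, instead of carbon, to the face the allylsilane had preferred. The methallyl group is thereby left on the exo side and the product is 27, where the route resumes at step 18.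

Step 16. The cuprate sequence may stop after the first methyl transfer, or the cyclopropylcopper intermediate may be protonated, leaving monomethyl cyclopropanes that are hard to separate. Fallback: from 24, bromine–lithium exchange with n-BuLi at −100 °C in THF and capture of the cyclopropyl carbenoid with MeI should give the 7-bromo-7-methylcyclopropane F4. A second exchange with n-BuLi at −78 °C followed by MeI gives 26, the entry to step 17.

Further compounds
F1 | step 6 | dimethyl (3aR,4R,7aS)-3a-[3,5-bis(benzyloxy)-2-bromophenoxy]-4-methyl-3-oxo-2,3,3a,4,5,7a-hexahydro-1H-indene-1,1-dicarboxylate (enantiomer of 14) | O(c1cc(OCc2ccccc2)cc(OCc2ccccc2)c1Br)[C@@]12C(=O)CC(C(=O)OC)(C(=O)OC)[C@@H]1C=CC[C@H]2C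
F2 | step 17 | cage aryl ketone at C-α with C1-methyl and gem-dimethylcyclopropane, bis(benzyl ether) | O=C1c2c(OCc3ccccc3)cc(OCc3ccccc3)cc2O[C@]23CC[C@@]1(C)[C@H]2[C@H]1[C@@H](C[C@@H]3C)C1(C)C
F3 | step 17 | tertiary C-α carbinol bearing the 2-methylallyl group (carbinol configuration not specified) | C=C(C)CC1(O)c2c(OCc3ccccc3)cc(OCc3ccccc3)cc2O[C@]23CC[C@@]1(C)[C@H]2[C@H]1[C@@H](C[C@@H]3C)C1(C)C
F4 | step 16 | 7-bromo-7-methylcyclopropane analogue of 26 (configuration at the cyclopropane CBrMe carbon not specified) | COC1c2c(OCc3ccccc3)cc(OCc3ccccc3)cc2O[C@]23CC[C@@]1(C)[C@H]2[C@H]1[C@@H](C[C@@H]3C)C1(C)Br
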